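## Retrosynthetic overview

1. 34 ⇐ 32: the ten-membered ring is closed last by ethylene-mediated enyne cross-metathesis and ring-closing metathesis, which creates C5=C16 and the Z C3=C4 alkene.
2. 32 ⇐ 24 + 26: the C6–C7 bond and the chloride come from an anti-selective chloroallenylzinc addition; the γ-lactone is then closed by oxidation at C19.
3. 24 ⇐ 18 + 21: the C8–C9 bond comes from an aldol of a butyrolactone enolate (C7, C8, C17–C19, made from 1) with the ring A aldehyde.
4. 18 ⇐ 11 ⇐ 8: ring A is made by a Mn(OAc)3/Cu(OAc)2 oxidative free-radical 6-endo cyclization that forms C1–C10, the quaternary C1, C10 and the 11(20)-methylene in one step (key step).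
5. Ring order: ring A (radical), then γ-lactone, then ten-membered ring.

Atom numbers are those of the target: ring A = C1, C10–C14; C15 = methyl on C1; C20 = methylene on C11; C16 = methylene on C5; lactone = C7–O–C19(=O)–C17(C18)–C8.

Assumption: the sense of induction of the (−)-8-phenylmenthyl ester (step 6) and of Ru(OAc)2[(S)-BINAP] (step 13) is taken from the closest known cases; if either proved opposite, the antipodal auxiliary or ligand would be used with no other change.

## Route

Step 1
Reactants: 1 4-methylfuran-2(5H)-one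
Product: 2 (Z)-2-methylbut-2-ene-1,4-diol
Conditions: i-Bu2AlH (3 equiv), CH2Cl2, −78 → 0 °C; Rochelle salt work-up
Reagents that add atoms: none
Why: 1,2-Selective hydride reduction of the unsaturated lactone opens it to the diol, and the Z geometry of the trisubstituted alkene is inherited from the ring.

Step 2
Reactants: 2 (Z)-2-methylbut-2-ene-1,4-diol
Product: 3 (Z)-4-[(tert-butyldiphenylsilyl)oxy]-2-methylbut-2-en-1-ol
Conditions: t-BuPh2SiCl (1.0 equiv), imidazole, CH2Cl2, −40 °C
Reagents that add atoms: tert-butyl(chloro)diphenylsilane, CC(C)(C)[Si](Cl)(c1ccccc1)c1ccccc1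
Why: Regioselective monosilylation at the less hindered allylic CH2OH (on the CH= carbon, not on the methyl-bearing carbon); the minor regioisomer is removed by chromatography.

Step 3
Reactants: 3 (Z)-4-[(tert-butyldiphenylsilyl)oxy]-2-methylbut-2-en-1-ol
Product: 4 (Z)-[(4-bromo-3-methylbut-2-en-1-yl)oxy](tert-butyl)diphenylsilane
Conditions: CBr4, PPh3, CH2Cl2, 0 °C
Reagents that add atoms: carbon tetrabromide, BrC(Br)(Br)Br
Why: Appel bromination of the primary allylic alcohol under neutral conditions keeps the Z alkene.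

Step 4
Reactants: 5 methyl 3-oxobutanoate
Product: 6 (1R,2S,5R)-5-methyl-2-(2-phenylpropan-2-yl)cyclohexyl 3-oxobutanoate
Conditions: (−)-8-phenylmenthol (recoverable auxiliary), DMAP (0.3 equiv), toluene, reflux, −MeOH
Reagents that add atoms: (−)-8-phenylmenthol, O[C@@H]1C[C@H](C)CC[C@H]1C(C)(C)c1ccccc1
Why: DMAP-catalysed transesterification of a β-keto ester (via the acylketene) installs the chiral auxiliary.

Step 5
Reactants: 6 8-phenylmenthyl 3-oxobutanoate; 4 (Z)-allylic bromide
Product: 8 8-phenylmenthyl (Z)-8-[(tert-butyldiphenylsilyl)oxy]-2,6-dimethyl-3-oxooct-6-enoate (both C2 epimers), via monoalkylated keto ester enolate 7 (not isolated)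
Conditions: NaH, THF, 0 °C; n-BuLi, 0 °C; 4, −20 → 0 °C; then MeI, rt
Reagents that add atoms: iodomethane, CI
Why: Huckin–Weiler dianion γ-alkylation (SN2 at the primary allylic bromide, Z retained) followed by C-methylation of the remaining β-keto ester enolate in the same flask; the C2 epimers converge in step 6.

Step 6
Reactants: 8 (Z)-unsaturated α-methyl β-keto ester
Product: 11 ring A keto ester (C14 ketone; auxiliary ester on C1; CH2OSi on C10; 11(20)-methylene), via keto ester α-radical 9 (not isolated), via cyclized tertiary radical 10 (not isolated)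
Conditions: Mn(OAc)3·2H2O (2.2 equiv), Cu(OAc)2·H2O (1.0 equiv), degassed AcOH (0.03 M), 40 °C
Reagents that add atoms: none
Why: Snider-type oxidative free-radical cyclization, in which trivalent manganese oxidises the enol to radical 9, 9 closes 6-endo on C10 through a chair transition state (C1–C10 bond, quaternary C1), and divalent copper oxidises tertiary radical 10 with loss of a methyl hydrogen to the exocyclic alkene; the ester sits axial (carbonyl anti to the ketone, as in E-alkene cyclizations of this type that give the ester cis to the C10 substituent), the Z alkene therefore delivers the CH2OSi arm axial and trans to the ester (C10), and the 8-phenylmenthyl group shields one face of the radical (absolute configuration at C1).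

Step 7
Reactants: 11 ring A keto ester
Product: 13 ring A diol (14-OH cis to the CH2OH on C1; C9 silyl ether), via hydroxy ester 12 (not isolated)
Conditions: LiBH(s-Bu)3, THF, −78 → −20 °C; then LiAlH4, 0 °C → rt
Reagents that add atoms: none
Why: The bulky borohydride attacks the ketone from the methyl face, anti to the large ester (equatorial attack in the reactive chair), to give the 14-alcohol cis to the ester, and LiAlH4 then reduces the hindered ester and releases the auxiliary for recovery.

Step 8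
Reactants: 13 ring A diol
Product: 14 ring A hydroxy aldehyde (C2 = CHO; 14-OH free)
Conditions: TEMPO (10 mol %), PhI(OAc)2, CH2Cl2, rt
Reagents that add atoms: none
Why: Oxoammonium (TEMPO/PhI(OAc)2) oxidation is selective for the primary alcohol over the hindered axial secondary one, and the aldehyde has no α-hydrogen.

Step 9
Reactants: 14 ring A hydroxy aldehyde
Product: 15 ring A allylic 1,3-diol (C2 carbinol bearing vinyl; 2S; anti to 14-OH)
Conditions: CH2=CHMgBr (3.5 equiv), THF, −78 → −30 °C
Reagents that add atoms: vinylmagnesium bromide, C=C[Mg]Br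
Why: Chelation-controlled (Cram–Reetz) Grignard addition, in which the magnesium alkoxide of the axial 14-OH chelates the aldehyde and vinyl adds to the face remote from the C10 arm, gives the anti-1,3-diol with the C2 configuration of the target.

Step 10
Reactants: 15 ring A allylic 1,3-diol
Product: 16 C2/C14 acetonide (cis-fused 1,3-dioxane; C9 silyl ether)
Conditions: Me2C(OMe)2, PPTS (cat.), CH2Cl2, rt
Reagents that add atoms: 2,2-dimethoxypropane, COC(C)(C)OC
Why: Acid-catalysed transacetalization protects the 1,3-diol as its acetonide, stable to the basic and organometallic steps that follow.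

Step 11
Reactants: 16 acetonide silyl ether
Product: 17 acetonide primary alcohol (C9-OH)
Conditions: Bu4NF, THF, 0 °C → rt
Reagents that add atoms: none
Why: Fluoride cleaves the silyl ether; the acetonide and both alkenes are inert.

Step 12
Reactants: 17 acetonide primary alcohol
Product: 18 ring A aldehyde (C9 = CHO)
Conditions: TEMPO (10 mol %), PhI(OAc)2, CH2Cl2, rt; used crude
Reagents that add atoms: none
Why: Neutral oxoammonium oxidation gives the β,γ-unsaturated aldehyde without epimerizing C10 or moving the exocyclic alkene into conjugation.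

Step 13
Reactants: 1 4-methylfuran-2(5H)-one
Product: 19 (R)-4-methyldihydrofuran-2(3H)-one
Conditions: H2 (50 atm), Ru(OAc)2[(S)-BINAP] (0.5 mol %), MeOH/CH2Cl2, 50 °C
Reagents that add atoms: none
Why: Noyori-type asymmetric hydrogenation of the butenolide sets the methyl-bearing centre that becomes C17.

Step 14
Reactants: 19 (R)-4-methyldihydrofuran-2(3H)-one
Product: 21 trans-4-methyl-3-[(triethylsilyl)oxy]dihydrofuran-2(3H)-one (methyl carbon as in 19), via silyl ketene acetal 20 (not isolated)
Conditions: LiN(i-Pr)2, THF, −78 °C; Et3SiCl; then mCPBA, hexane, −15 °C → rt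
Reagents that add atoms: chlorotriethylsilane, CC[Si](Cl)(CC)CC; 3-chloroperbenzoic acid, O=C(OO)c1cccc(Cl)c1
Why: Rubottom oxidation of the ketene silyl acetal with silyl migration gives the α-silyloxy lactone, mainly trans to the methyl group; this centre is planarized again in step 15, so its configuration is immaterial.

Step 15
Reactants: 21 α-silyloxy lactone; 18 ring A aldehyde
Product: 23 aldol bis(triethylsilyl) ether (C8–C9 bond; lactone carbonyl = C7), via aldol adduct 22 (not isolated)
Conditions: 21, LiN(i-Pr)2, THF, −78 °C; 18, −78 °C; then Et3SiOTf, 2,6-lutidine, −78 → −40 °C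
Reagents that add atoms: triethylsilyl trifluoromethanesulfonate, CC[Si](CC)(CC)OS(=O)(=O)C(F)(F)F
Why: Lithium lactone enolate aldol through a Zimmerman–Traxler chair, in which the aldehyde adds anti to the β-methyl group (sets C8 relative to C17) and the silyloxy group cis to O–Li gives the 8,9-syn relationship (sets C9); the aldolate is silylated in the same flask to prevent retro-aldol.

Step 16
Reactants: 23 aldol bis(triethylsilyl) ether
Product: 24 lactol (C7 hemiacetal; anomer mixture)
Conditions: i-Bu2AlH (1.3 equiv), CH2Cl2, −78 °C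
Reagents that add atoms: none
Why: Partial reduction of the lactone stops at the tetrahedral aluminate, giving the lactol as a masked C7 aldehyde.

Step 17
Reactants: 25 3-chloroprop-1-yne
Product: 26 (3-chloroprop-1-yn-1-yl)trimethylsilane
Conditions: n-BuLi, Et2O, −78 °C; Me3SiCl
Reagents that add atoms: chlorotrimethylsilane, C[Si](C)(C)Cl
Why: Acetylide formation and C-silylation at low temperature leave the propargylic chloride untouched.

Step 18
Reactants: 24 lactol; 26 (3-chloroprop-1-yn-1-yl)trimethylsilane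
Product: 28 chlorohydrin diol (7-OH; 6-Cl; C4≡C5 silylalkyne; 19-OH), via chloroallenylzinc bromide 27 (not isolated)
Conditions: 26 (3 equiv), ZnBr2, LiN(i-Pr)2, THF, −80 °C; then 24, −80 → 0 °C
Reagents that add atoms: none
Why: Chemla–Normant-type addition of the γ-chloroallenylzinc reagent to the open hydroxy aldehyde through a cyclic SE2′ transition state gives the anti chlorohydrin (C6 relative to C7), and Felkin–Anh attack anti to the non-chelating 8-silyloxy group sets C7 (one equivalent of 27 is consumed by the lactol O–H).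

Step 19
Reactants: 28 chlorohydrin diol
Product: 29 protected γ-lactone (C19(=O)–O–C7)
Conditions: TEMPO (20 mol %), PhI(OAc)2 (2.5 equiv), CH2Cl2, rt
Reagents that add atoms: none
Why: Oxoammonium oxidation of the primary 19-OH to the aldehyde, lactol formation with 7-OH and a second oxidation give the γ-lactone; with no free 7-alkoxide left, the chlorohydrin cannot close to an epoxide.

Step 20
Reactants: 29 protected γ-lactone
Product: 31 tetraol terminal alkyne (2-, 8-, 9-, 14-OH), via acetonide diol 30 (not isolated)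
Conditions: Bu4NF, AcOH, THF, 0 °C → rt; then TsOH·H2O, MeOH, rt
Reagents that add atoms: none
Why: Buffered fluoride removes the alkynyl and both O-triethylsilyl groups without base-induced retro-aldol or lactone migration, and mild acid then cleaves the acetonide.

Step 21
Reactants: 31 tetraol terminal alkyne
Product: 32 triacetate (2-, 9-, 14-OAc; 8-OH free)
Conditions: Ac2O, pyridine, DMAP (cat.), CH2Cl2, rt
Reagents that add atoms: acetic anhydride, CC(=O)OC(C)=O
Why: DMAP-catalysed acetylation esterifies the three secondary alcohols, while the tertiary 8-OH does not react at room temperature.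

Step 22
Reactants: 32 triacetate enyne
Product: 34 CNP0178742.1, via triene 33 (not isolated)
Conditions: second-generation Grubbs catalyst (10 mol %), ethylene (1 atm), toluene (2 mM), 40 °C; then argon purge, 80 °C
Reagents that add atoms: ethylene, C=C
Why: Enyne cross-metathesis with ethylene turns the terminal alkyne into the 2-substituted butadiene (C5=C16 and C4=CH2), and ring-closing metathesis of its monosubstituted alkene with the C2 vinyl group closes the ten-membered ring; ring strain allows only the Z C3=C4 alkene, and the 1,1-disubstituted alkenes do not compete.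

## Compound list

1 | 4-methylfuran-2(5H)-one | CC1=CC(=O)OC1 | starting material
2 | (Z)-2-methylbut-2-ene-1,4-diol | OC/C=C(/C)CO | intermediate
3 | (Z)-4-[(tert-butyldiphenylsilyl)oxy]-2-methylbut-2-en-1-ol | CC(C)(C)[Si](OC/C=C(/C)CO)(c1ccccc1)c1ccccc1 | intermediate
4 | (Z)-[(4-bromo-3-methylbut-2-en-1-yl)oxy](tert-butyl)diphenylsilane | CC(C)(C)[Si](OC/C=C(/C)CBr)(c1ccccc1)c1ccccc1 | intermediate
5 | methyl 3-oxobutanoate | COC(=O)CC(C)=O | starting material
6 | (1R,2S,5R)-5-methyl-2-(2-phenylpropan-2-yl)cyclohexyl 3-oxobutanoate | CC(=O)CC(=O)O[C@@H]1C[C@H](C)CC[C@H]1C(C)(C)c1ccccc1 | intermediate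
7 | 8-phenylmenthyl (Z)-8-[(tert-butyldiphenylsilyl)oxy]-6-methyl-3-oxooct-6-enoate (present as its sodium enolate) | CC(C)(C)[Si](OC/C=C(/C)CCC(=O)CC(=O)O[C@@H]1C[C@H](C)CC[C@H]1C(C)(C)c1ccccc1)(c1ccccc1)c1ccccc1 | intermediate
8 | 8-phenylmenthyl (Z)-8-[(tert-butyldiphenylsilyl)oxy]-2,6-dimethyl-3-oxooct-6-enoate (C2 epimers) | CC(C)(C)[Si](OC/C=C(/C)CCC(=O)C(C)C(=O)O[C@@H]1C[C@H](C)CC[C@H]1C(C)(C)c1ccccc1)(c1ccccc1)c1ccccc1 | intermediate
9 | C2-centred α-keto ester radical of 8 | CC(C)(C)[Si](OC/C=C(/C)CCC(=O)[C](C)C(=O)O[C@@H]1C[C@H](C)CC[C@H]1C(C)(C)c1ccccc1)(c1ccccc1)c1ccccc1 | intermediate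
10 | cyclized tertiary C11 radical (ring A formed; C1 and C10 as in the target) | C[C]1CCC(=O)[C@](C)(C(=O)O[C@@H]2C[C@H](C)CC[C@H]2C(C)(C)c2ccccc2)[C@H]1CO[Si](c1ccccc1)(c1ccccc1)C(C)(C)C | intermediate
11 | 8-phenylmenthyl (1R,2S)-2-{[(tert-butyldiphenylsilyl)oxy]methyl}-1-methyl-3-methylidene-6-oxocyclohexane-1-carboxylate (ring A keto ester) | C=C1CCC(=O)[C@](C)(C(=O)O[C@@H]2C[C@H](C)CC[C@H]2C(C)(C)c2ccccc2)[C@H]1CO[Si](c1ccccc1)(c1ccccc1)C(C)(C)C | intermediate
12 | ring A hydroxy ester (14-OH cis to the ester, configured as C14 of the target) | C=C1CC[C@H](O)[C@](C)(C(=O)O[C@@H]2C[C@H](C)CC[C@H]2C(C)(C)c2ccccc2)[C@H]1CO[Si](c1ccccc1)(c1ccccc1)C(C)(C)C | intermediate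
13 | ring A diol: 3-{[(tert-butyldiphenylsilyl)oxy]methyl}-2-(hydroxymethyl)-2-methyl-4-methylidenecyclohexan-1-ol, C1, C10, C14 as in the target | C=C1CC[C@H](O)[C@](C)(CO)[C@H]1CO[Si](c1ccccc1)(c1ccccc1)C(C)(C)C | intermediate
14 | ring A hydroxy aldehyde (C2 = CHO), C1, C10, C14 as in the target | C=C1CC[C@H](O)[C@](C)(C=O)[C@H]1CO[Si](c1ccccc1)(c1ccccc1)C(C)(C)C | intermediate
15 | ring A allylic 1,3-diol (C2 vinyl carbinol, 2S, anti to 14-OH) | C=C1CC[C@H](O)[C@](C)([C@@H](O)C=C)[C@H]1CO[Si](c1ccccc1)(c1ccccc1)C(C)(C)C | intermediate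
16 | C2/C14 acetonide of 15 (cis-fused 2,2-dimethyl-1,3-dioxane), C9 silyl ether | C=C1CC[C@@H]2OC(C)(C)O[C@@H](C=C)[C@]2(C)[C@H]1CO[Si](c1ccccc1)(c1ccccc1)C(C)(C)C | intermediate
17 | acetonide primary alcohol (C9-OH) | C=C1CC[C@@H]2OC(C)(C)O[C@@H](C=C)[C@]2(C)[C@H]1CO | intermediate
18 | ring A aldehyde (C9 = CHO), acetonide | C=C1CC[C@@H]2OC(C)(C)O[C@@H](C=C)[C@]2(C)[C@H]1C=O | intermediate
19 | (R)-4-methyldihydrofuran-2(3H)-one | C[C@H]1COC(=O)C1 | intermediate
20 | triethyl{[(4R)-4-methyl-4,5-dihydrofuran-2-yl]oxy}silane | C[C@H]1COC(O[Si](CC)(CC)CC)=C1 | intermediate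
21 | trans-4-methyl-3-[(triethylsilyl)oxy]dihydrofuran-2(3H)-one (methyl carbon as in 19) | C[C@H]1COC(=O)[C@@H]1O[Si](CC)(CC)CC | intermediate
22 | aldol adduct (free 9-OH; 8-O-triethylsilyl; lactone C7=O; C8, C9, C17 as in the target) | C=C1CC[C@@H]2OC(C)(C)O[C@@H](C=C)[C@]2(C)[C@H]1[C@H](O)[C@@]3(O[Si](CC)(CC)CC)C(=O)OC[C@@H]3C | intermediate
23 | aldol bis(triethylsilyl) ether (8-O and 9-O silylated) | C=C1CC[C@@H]2OC(C)(C)O[C@@H](C=C)[C@]2(C)[C@H]1[C@H](O[Si](CC)(CC)CC)[C@@]3(O[Si](CC)(CC)CC)C(=O)OC[C@@H]3C | intermediate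
24 | lactol (C7 hemiacetal, anomer mixture) | C=C1CC[C@@H]2OC(C)(C)O[C@@H](C=C)[C@]2(C)[C@H]1[C@H](O[Si](CC)(CC)CC)[C@@]3(O[Si](CC)(CC)CC)C(O)OC[C@@H]3C | intermediate
25 | 3-chloroprop-1-yne | ClCC#C | starting material
26 | (3-chloroprop-1-yn-1-yl)trimethylsilane | ClCC#C[Si](C)(C)C | intermediate
27 | [3-chloro-1-(trimethylsilyl)propa-1,2-dien-1-yl]zinc bromide (racemic, labile) | ClC=C=C([Zn]Br)[Si](C)(C)C | intermediate
28 | chlorohydrin diol (7-OH, 6-Cl anti; C4≡C5 silylalkyne; 19-OH; C6, C7, C8, C9, C17 as in the target) | C=C1CC[C@@H]2OC(C)(C)O[C@@H](C=C)[C@]2(C)[C@H]1[C@H](O[Si](CC)(CC)CC)[C@](O[Si](CC)(CC)CC)([C@@H](C)CO)[C@@H](O)[C@@H](Cl)C#C[Si](C)(C)C | intermediate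
29 | protected γ-lactone (C19(=O)–O–C7), acetonide, two O-triethylsilyl groups, silylalkyne | C=C1CC[C@@H]2OC(C)(C)O[C@@H](C=C)[C@]2(C)[C@H]1[C@H](O[Si](CC)(CC)CC)[C@]3(O[Si](CC)(CC)CC)[C@@H](C)C(=O)O[C@H]3[C@@H](Cl)C#C[Si](C)(C)C | intermediate
30 | acetonide diol (8-OH, 9-OH free; terminal alkyne) | C=C1CC[C@@H]2OC(C)(C)O[C@@H](C=C)[C@]2(C)[C@H]1[C@H](O)[C@]3(O)[C@@H](C)C(=O)O[C@H]3[C@@H](Cl)C#C | intermediate
31 | tetraol terminal alkyne (2-, 8-, 9-, 14-OH) | C=C1CC[C@H](O)[C@](C)([C@@H](O)C=C)[C@H]1[C@H](O)[C@]3(O)[C@@H](C)C(=O)O[C@H]3[C@@H](Cl)C#C | intermediate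
32 | triacetate enyne (2-, 9-, 14-OAc; 8-OH) | C=C1CC[C@H](OC(C)=O)[C@](C)([C@@H](OC(C)=O)C=C)[C@H]1[C@H](OC(C)=O)[C@]3(O)[C@@H](C)C(=O)O[C@H]3[C@@H](Cl)C#C | intermediate
33 | triacetate triene (C5 bears =CH2 and CH=CH2) | C=C1CC[C@H](OC(C)=O)[C@](C)([C@@H](OC(C)=O)C=C)[C@H]1[C@H](OC(C)=O)[C@]3(O)[C@@H](C)C(=O)O[C@H]3[C@@H](Cl)C(=C)C=C | intermediate
34 | CNP0178742.1 (1R,2S,3Z,6S,7R,8R,9S,10S,14S,17R) | C=C1CC[C@H](OC(C)=O)[C@]2(C)[C@@H](OC(C)=O)/C=C\C(=C)[C@H](Cl)[C@@H]3OC(=O)[C@H](C)[C@@]3(O)[C@@H](OC(C)=O)[C@@H]12 | target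

## Step count and risk

Total steps: 22. Longest linear sequence: 18 steps (1, 2, 3, 5, 6, 7, 8, 9, 10, 11, 12, 15, 16, 18, 19, 20, 21, 22).

**Step 6 (radical cyclization).** The C10 configuration relies on the Z alkene reacting through the chair with the CH2OSi arm axial, the absolute sense relies on the auxiliary, and copper-mediated elimination may give some endocyclic alkene. The fallback sets out from 8 and comes back at 11. Selenenylation of 8 (PhSeCl, pyridine, CH2Cl2) gives the α-phenylselenyl keto ester F1. Sunlamp irradiation in benzene then runs the same 6-endo closure as a phenylselenyl group-transfer chain, without a metal oxidant, to the tertiary selenide F2. Oxidation (H2O2, pyridine) and selenoxide syn-elimination toward the methyl group give 11.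

**Step 15 (aldol).** The enolate-controlled facial choice at the aldehyde opposes the Felkin–Anh preference of C10 (C1 as the large group), so the C9 epimer may dominate. The fallback sets out from 18 and 21 and comes back at 23. The aldol is run without silyl trapping; if the 9-epimeric aldol F3 is the main product, it is oxidised (Dess–Martin periodinane) to the β-keto lactone F4. Reduction with LiBH(s-Bu)3 then sets C9 by substrate control (hydride anti to C1), which gives 22, and Et3SiOTf gives 23.

**Step 22 (macrocyclization).** A ten-membered ring closure on a flexible triacetate may give oligomers or stall at triene 33. The fallback sets out from 29 and comes back at 34; it moves ring closure ahead of deprotection and builds the diene separately. AgNO3-catalysed C-desilylation (aqueous acetone) gives the protected terminal alkyne F5. Cross-metathesis with ethylene (second-generation Grubbs catalyst) gives the isolated protected triene F6. Ring-closing metathesis of F6 with the second-generation Hoveyda–Grubbs catalyst, where the cis-fused acetonide holds the C2 vinyl group toward the diene, gives the protected macrocycle F7. Bu4NF/AcOH then TsOH/MeOH gives the macrocyclic tetraol F8, and acetylation (Ac2O, pyridine, DMAP) gives 34.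

## Further compounds

F1 | step 6 | 8-phenylmenthyl (Z)-8-[(tert-butyldiphenylsilyl)oxy]-2,6-dimethyl-3-oxo-2-(phenylselanyl)oct-6-enoate | CC(C)(C)[Si](OC/C=C(/C)CCC(=O)C(C)([Se]c1ccccc1)C(=O)O[C@@H]1C[C@H](C)CC[C@H]1C(C)(C)c1ccccc1)(c1ccccc1)c1ccccc1
F2 | step 6 | ring A keto ester carrying methyl and phenylselanyl on C11 (C1 and C10 as in 11) | CC1([Se]c2ccccc2)CCC(=O)[C@](C)(C(=O)O[C@@H]2C[C@H](C)CC[C@H]2C(C)(C)c2ccccc2)[C@H]1CO[Si](c1ccccc1)(c1ccccc1)C(C)(C)C
F3 | step 15 | 9-epimer of aldol adduct 22 | C=C1CC[C@@H]2OC(C)(C)O[C@@H](C=C)[C@]2(C)[C@H]1[C@@H](O)[C@@]3(O[Si](CC)(CC)CC)C(=O)OC[C@@H]3C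
F4 | step 15 | β-keto lactone (C9 ketone) | C=C1CC[C@@H]2OC(C)(C)O[C@@H](C=C)[C@]2(C)[C@H]1C(=O)[C@@]3(O[Si](CC)(CC)CC)C(=O)OC[C@@H]3C
F5 | step 22 | protected terminal alkyne (29 without the C-silyl group) | C=C1CC[C@@H]2OC(C)(C)O[C@@H](C=C)[C@]2(C)[C@H]1[C@H](O[Si](CC)(CC)CC)[C@]3(O[Si](CC)(CC)CC)[C@@H](C)C(=O)O[C@H]3[C@@H](Cl)C#C
F6 | step 22 | protected triene (C5 bears =CH2 and CH=CH2) | C=C1CC[C@@H]2OC(C)(C)O[C@@H](C=C)[C@]2(C)[C@H]1[C@H](O[Si](CC)(CC)CC)[C@]3(O[Si](CC)(CC)CC)[C@@H](C)C(=O)O[C@H]3[C@@H](Cl)C(=C)C=C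
F7 | step 22 | protected macrocycle (acetonide, 8-O and 9-O triethylsilyl, Z C3=C4) | C=C1CC[C@@H]4OC(C)(C)O[C@@H](/C=C\C(=C)[C@H](Cl)[C@@H]3OC(=O)[C@H](C)[C@@]3(O[Si](CC)(CC)CC)[C@@H](O[Si](CC)(CC)CC)[C@@H]12)[C@]24C
F8 | step 22 | macrocyclic tetraol (2-, 8-, 9-, 14-OH) | C=C1CC[C@H](O)[C@]2(C)[C@@H](O)/C=C\C(=C)[C@H](Cl)[C@@H]3OC(=O)[C@H](C)[C@@]3(O)[C@@H](O)[C@@H]12
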